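**Plan**

- Ring A is numbered C1 (CO2Me), C2 (CH3), C3 (O‑aryl), C4 (OH), C5 (CH3), C6 (OH). The C6 hydroxyl next to the ester lies para to the aryloxy carbon C3, and C5(CH3)–C4(OH) is a propyne‑shaped unit with oxygen on one carbon. This is the substitution pattern left by a vinylketene/ynol‑ether benzannulation.
- Retrosynthesis: remove the ring B allyl ester and the ring B C–CHO bond (at the only aromatic C–H). Then cut ring A at C6–C5, C4–C3 and C6–C1, which gives an aryloxy(vinyl)ketene and 1‑siloxypropyne.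
- The ketene comes from an acid chloride. That is cut at its C3=C4 alkene (Wittig) and at the O–C(sp3) ether bond (SN2) to give the ring B phenol and tert‑butyl 2‑chloroacetoacetate.
- Forward: ring B is taken from orsellinic acid (allyl ester, chlorination, silylation). The chain is hung on its phenol oxygen at sp3 carbon. Ring A is grown on that oxygen in step 10, followed by desilylation, formylation and deallylation.
- Stereochemistry: the target has no stereocentre. The racemic chain carbon is erased in step 10. The only element that must be held is the E enoate (step 6), which keeps the ketene from closing onto the ester oxygen.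

Key step: step 10

Assumption: the minor 3‑chloro isomer of step 2 and the minor Z alkene of step 6 are removed by crystallisation or chromatography.

Abbreviation: ArO = 2‑[(prop‑2‑enyloxy)carbonyl]‑4‑chloro‑3‑methyl‑5‑(triisopropylsilyloxy)phenoxy, the phenoxy residue of compound 4.

**Route**

Step 1
Reactants: 1 orsellinic acid (2,4‑dihydroxy‑6‑methylbenzoic acid)
Product: 2 prop‑2‑enyl 2,4‑dihydroxy‑6‑methylbenzoate
Conditions: allyl bromide, KHCO3, DMF, rt
Reagents that add atoms: allyl bromide, C=CCBr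
Why: Carboxylate O‑alkylation (SN2), in which KHCO3 deprotonates only the carboxylic acid and not the phenols, so the acid is esterified without ether formation and without heating that would decarboxylate 1.

Step 2
Reactants: 2 prop‑2‑enyl 2,4‑dihydroxy‑6‑methylbenzoate
Product: 3 prop‑2‑enyl 3‑chloro‑4,6‑dihydroxy‑2‑methylbenzoate
Conditions: SO2Cl2 (1.0 equiv), Et2O, 0 °C
Reagents that add atoms: sulfuryl chloride, ClS(Cl)(=O)=O
Why: Electrophilic aromatic chlorination, which in orsellinate esters goes mainly to the carbon between the free para‑hydroxyl and the methyl group (para to the chelated hydroxyl), as in the usual preparations of 5‑chloroorsellinates, while one equivalent at 0 °C should leave the isolated allyl alkene untouched.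

Step 3
Reactants: 3 prop‑2‑enyl 3‑chloro‑4,6‑dihydroxy‑2‑methylbenzoate
Product: 4 prop‑2‑enyl 3‑chloro‑6‑hydroxy‑2‑methyl‑4‑(triisopropylsilyloxy)benzoate
Conditions: i‑Pr3SiCl, imidazole, DMF, 0 °C → rt
Reagents that add atoms: chlorotriisopropylsilane, CC(C)[Si](Cl)(C(C)C)C(C)C
Why: Silyl ether formation, selective for the hydroxyl para to the ester because it is the more acidic one and is not held in the hydrogen bond to the ester carbonyl, so the chelated ortho‑hydroxyl stays free for step 5.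

Step 4
Reactants: 5 tert‑butyl 3‑oxobutanoate
Product: 6 tert‑butyl 2‑chloro‑3‑oxobutanoate (racemic)
Conditions: SO2Cl2, CH2Cl2, 0 °C
Reagents that add atoms: sulfuryl chloride, ClS(Cl)(=O)=O
Why: α‑Chlorination of a β‑keto ester through its enol, the standard route to 2‑chloroacetoacetates, run cold so that the HCl formed does not cleave the tert‑butyl ester.

Step 5
Reactants: 4 prop‑2‑enyl 3‑chloro‑6‑hydroxy‑2‑methyl‑4‑(triisopropylsilyloxy)benzoate; 6 tert‑butyl 2‑chloro‑3‑oxobutanoate
Product: 7 tert‑butyl 2‑(ArO)‑3‑oxobutanoate (racemic)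
Conditions: K2CO3, NaI (cat.), acetone, 45 °C
Reagents that add atoms: none
Why: Williamson ether synthesis (SN2) at a carbon activated by two carbonyl groups, which makes the crowded aryl–O–C bond at sp3 carbon and places the aryloxy group unambiguously next to the tert‑butyl ester, under dry carbonate conditions that should spare the aryl silyl ether and the hindered allyl benzoate.

Step 6
Reactants: 7 tert‑butyl 2‑(ArO)‑3‑oxobutanoate
Product: 8 1‑tert‑butyl 5‑methyl (E)‑2‑(ArO)‑3‑methylpent‑3‑enedioate (racemic)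
Conditions: Ph3P=CHCO2Me (2 equiv), toluene, 100 °C; E isomer separated by chromatography
Reagents that add atoms: methyl (triphenylphosphoranylidene)acetate, COC(=O)C=P(c1ccccc1)(c1ccccc1)c1ccccc1
Why: Wittig olefination of a ketone activated by its α‑aryloxy and α‑ester groups with a stabilised ylide too weakly basic to hold 7 as its enolate, expected to put the bulky C2 substituent trans to CO2Me (E), while C2 stays racemic, which does not matter because it becomes sp2 in step 10.

Step 7
Reactants: 8 1‑tert‑butyl 5‑methyl (E)‑2‑(ArO)‑3‑methylpent‑3‑enedioate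
Product: 9 (E)‑2‑(ArO)‑5‑methoxy‑3‑methyl‑5‑oxopent‑3‑enoic acid (racemic)
Conditions: CF3CO2H, CH2Cl2, 0 °C → rt
Reagents that add atoms: none
Why: Acidolysis of the tert‑butyl ester (loss of isobutene) frees only the carboxyl on the aryloxy carbon, so the two chain ends are distinguished by their ester groups and not by a selective saponification that a base‑induced double‑bond shift would undermine, while the methyl and allyl esters and the electron‑poor aryl silyl ether should survive.

Step 8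
Reactants: 9 (E)‑2‑(ArO)‑5‑methoxy‑3‑methyl‑5‑oxopent‑3‑enoic acid
Product: 10 methyl (E)‑4‑(ArO)‑5‑chloro‑3‑methyl‑5‑oxopent‑2‑enoate (racemic acid chloride)
Conditions: (COCl)2, DMF (cat.), CH2Cl2, 0 °C → rt; concentrated and used crude
Reagents that add atoms: oxalyl chloride, ClC(=O)C(Cl)=O
Why: Acid chloride formation with oxalyl chloride under chloroiminium (Vilsmeier‑type) catalysis, mild enough for the silyl ether, the esters and the E enoate.

Step 9
Reactants: 11 propyne
Product: 14 1‑(triisopropylsilyloxy)propyne, via 1‑propynyllithium 12 (not isolated), via lithium propynolate 13 (not isolated)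
Conditions: n‑BuLi, THF, −78 °C; t‑BuOOLi (from t‑BuOOH, LiN(SiMe3)2), −78 → 0 °C; i‑Pr3SiOSO2CF3, −78 → 0 °C
Reagents that add atoms: tert‑butyl hydroperoxide, CC(C)(C)OO; triisopropylsilyl trifluoromethanesulfonate, CC(C)[Si](C(C)C)(C(C)C)OS(=O)(=O)C(F)(F)F
Why: Oxidation of a lithium acetylide with lithium tert‑butylperoxide gives the ynolate (Julia ynolate synthesis), which the hard silyl triflate captures on oxygen to give a bulky, distillable ynol ether.

Step 10
Reactants: 10 methyl (E)‑4‑(ArO)‑5‑chloro‑3‑methyl‑5‑oxopent‑2‑enoate; 14 1‑(triisopropylsilyloxy)propyne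
Product: 19 methyl 3‑(ArO)‑6‑hydroxy‑2,5‑dimethyl‑4‑(triisopropylsilyloxy)benzoate, via aryloxy(vinyl)ketene 15 (not isolated), via 3‑siloxy‑4‑vinylcyclobutenone 16 (not isolated), via dienylketene 17 (not isolated), via cyclohexadienone 18 (not isolated)
Conditions: 14 (1.5 equiv), Et3N (1.3 equiv, slow addition), toluene, rt; then 90 °C
Reagents that add atoms: none
Why: Et3N removes HCl from 10 (the C–H between the acyl chloride, the aryloxy group and the enoate) to give ketene 15, whose electrophilic carbonyl carbon bonds to the nucleophilic methyl‑bearing carbon of ynol ether 14 while the siloxy carbon bonds to the aryloxy carbon, a [2+2] cycloaddition that gives cyclobutenone 16. On warming, 16 opens by conrotatory four‑electron electrocyclic cleavage to dienylketene 17, which closes ring A by thermal disrotatory six‑electron electrocyclisation (ketene carbon to the ester‑bearing vinyl carbon), and cyclohexadienone 18 tautomerises to phenol 19, whose new hydroxyl is hydrogen‑bonded to the ester. The closest known reaction is the Danheiser benzannulation of vinylketenes with siloxyalkynes, with the ketene made here by dehydrochlorination of an acid chloride as in Staudinger and ketene–alkene cycloadditions. No stereocentre is formed, since the racemic carbon of 10 becomes sp2 in 15 and the sp3 carbon of 18 is lost on aromatisation. Three selectivities are needed: the [2+2] regiochemistry, secured by the polarisation of the ynol ether; outward rotation of the aryloxy donor in the ring opening, which turns the vinyl group toward the ketene so that 17 can cyclise; and the E enoate of 10, which keeps the ester carbonyl away from the ketene carbon (a Z ketene would close through oxygen to a 6‑methoxy‑2‑pyranone). Slow addition of the amine with excess 14 present keeps the ketene concentration low and so should suppress dimerisation.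

Step 11
Reactants: 19 methyl 3‑(ArO)‑6‑hydroxy‑2,5‑dimethyl‑4‑(triisopropylsilyloxy)benzoate
Product: 20 methyl 3‑{2‑[(prop‑2‑enyloxy)carbonyl]‑4‑chloro‑5‑hydroxy‑3‑methylphenoxy}‑4,6‑dihydroxy‑2,5‑dimethylbenzoate
Conditions: Bu4NF, AcOH, THF, 0 °C → rt
Reagents that add atoms: none
Why: Fluoride‑induced desilylation of both aryl silyl ethers (Si–F bond formation), buffered with acetic acid so that the phenoxides do not attack the esters, frees the ring B hydroxyl that directs step 12.

Step 12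
Reactants: 20 methyl 3‑{2‑[(prop‑2‑enyloxy)carbonyl]‑4‑chloro‑5‑hydroxy‑3‑methylphenoxy}‑4,6‑dihydroxy‑2,5‑dimethylbenzoate
Product: 22 methyl 3‑{2‑[(prop‑2‑enyloxy)carbonyl]‑4‑chloro‑6‑formyl‑5‑hydroxy‑3‑methylphenoxy}‑4,6‑dihydroxy‑2,5‑dimethylbenzoate, via aryl(chloro)methyl methyl ether 21 (not isolated)
Conditions: Cl2CHOMe, TiCl4, CH2Cl2, −20 → 0 °C; then aq. HCl
Reagents that add atoms: dichloromethyl methyl ether, COC(Cl)Cl; water, O
Why: Rieche formylation, in which TiCl4 binds the ring B phenol and delivers the oxocarbenium ion to its ortho position, the only aromatic C–H in 20 (ring A is fully substituted and the other ortho position carries Cl), hydrolysis of 21 then giving the aldehyde, while the allyl ester blocks ipso attack with decarboxylation.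

Step 13
Reactants: 22 methyl 3‑{2‑[(prop‑2‑enyloxy)carbonyl]‑4‑chloro‑6‑formyl‑5‑hydroxy‑3‑methylphenoxy}‑4,6‑dihydroxy‑2,5‑dimethylbenzoate
Product: 23 3‑chloro‑5‑formyl‑4‑hydroxy‑6‑[2,4‑dihydroxy‑5‑(methoxycarbonyl)‑3,6‑dimethylphenoxy]‑2‑methylbenzoic acid (CNP0210944.0)
Conditions: Pd(PPh3)4 (5 mol %), PhSO2Na, THF/MeOH, rt; then 1 M HCl
Reagents that add atoms: none
Why: Tsuji–Trost deallylation, in which zerovalent palladium ionises the allyl ester to a π‑allyl complex that benzenesulfinate traps, releases the acid at room temperature under neutral conditions that should spare the aldehyde, the methyl ester, the aryl chloride and the decarboxylation‑prone benzoic acid.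

**Compound list**

1 | orsellinic acid (2,4‑dihydroxy‑6‑methylbenzoic acid) | Cc1cc(O)cc(O)c1C(=O)O | starting material
2 | prop‑2‑enyl 2,4‑dihydroxy‑6‑methylbenzoate | Cc1cc(O)cc(O)c1C(=O)OCC=C | intermediate
3 | prop‑2‑enyl 3‑chloro‑4,6‑dihydroxy‑2‑methylbenzoate | Cc1c(Cl)c(O)cc(O)c1C(=O)OCC=C | intermediate
4 | prop‑2‑enyl 3‑chloro‑6‑hydroxy‑2‑methyl‑4‑(triisopropylsilyloxy)benzoate | Cc1c(Cl)c(O[Si](C(C)C)(C(C)C)C(C)C)cc(O)c1C(=O)OCC=C | intermediate
5 | tert‑butyl 3‑oxobutanoate | CC(=O)CC(=O)OC(C)(C)C | starting material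
6 | tert‑butyl 2‑chloro‑3‑oxobutanoate (racemic) | CC(=O)C(Cl)C(=O)OC(C)(C)C | intermediate
7 | tert‑butyl 2‑(ArO)‑3‑oxobutanoate (racemic) | CC(=O)C(Oc1cc(O[Si](C(C)C)(C(C)C)C(C)C)c(Cl)c(C)c1C(=O)OCC=C)C(=O)OC(C)(C)C | intermediate
8 | 1‑tert‑butyl 5‑methyl (E)‑2‑(ArO)‑3‑methylpent‑3‑enedioate (racemic) | COC(=O)/C=C(\C)C(Oc1cc(O[Si](C(C)C)(C(C)C)C(C)C)c(Cl)c(C)c1C(=O)OCC=C)C(=O)OC(C)(C)C | intermediate
9 | (E)‑2‑(ArO)‑5‑methoxy‑3‑methyl‑5‑oxopent‑3‑enoic acid (racemic) | COC(=O)/C=C(\C)C(Oc1cc(O[Si](C(C)C)(C(C)C)C(C)C)c(Cl)c(C)c1C(=O)OCC=C)C(=O)O | intermediate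
10 | methyl (E)‑4‑(ArO)‑5‑chloro‑3‑methyl‑5‑oxopent‑2‑enoate (racemic acid chloride) | COC(=O)/C=C(\C)C(Oc1cc(O[Si](C(C)C)(C(C)C)C(C)C)c(Cl)c(C)c1C(=O)OCC=C)C(Cl)=O | intermediate
11 | propyne | CC#C | starting material
12 | 1‑propynyllithium | CC#C[Li] | intermediate (not isolated)
13 | lithium prop‑1‑yn‑1‑olate | CC#CO[Li] | intermediate (not isolated)
14 | 1‑(triisopropylsilyloxy)propyne | CC#CO[Si](C(C)C)(C(C)C)C(C)C | intermediate
15 | methyl (E)‑4‑(ArO)‑3‑methyl‑5‑oxopenta‑2,4‑dienoate (aryloxy(vinyl)ketene) | COC(=O)/C=C(\C)C(Oc1cc(O[Si](C(C)C)(C(C)C)C(C)C)c(Cl)c(C)c1C(=O)OCC=C)=C=O | intermediate (not isolated)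
16 | methyl (E)‑3‑[1‑(ArO)‑3‑methyl‑4‑oxo‑2‑(triisopropylsilyloxy)cyclobut‑2‑en‑1‑yl]but‑2‑enoate (racemic) | COC(=O)/C=C(\C)C1(Oc2cc(O[Si](C(C)C)(C(C)C)C(C)C)c(Cl)c(C)c2C(=O)OCC=C)C(=O)C(C)=C1O[Si](C(C)C)(C(C)C)C(C)C | intermediate (not isolated)
17 | methyl (2E,4Z)‑4‑(ArO)‑3,6‑dimethyl‑7‑oxo‑5‑(triisopropylsilyloxy)hepta‑2,4,6‑trienoate (dienylketene) | COC(=O)/C=C(\C)/C(Oc1cc(O[Si](C(C)C)(C(C)C)C(C)C)c(Cl)c(C)c1C(=O)OCC=C)=C(/O[Si](C(C)C)(C(C)C)C(C)C)C(C)=C=O | intermediate (not isolated)
18 | methyl 3‑(ArO)‑2,5‑dimethyl‑6‑oxo‑4‑(triisopropylsilyloxy)cyclohexa‑2,4‑diene‑1‑carboxylate (racemic) | COC(=O)C1C(C)=C(Oc2cc(O[Si](C(C)C)(C(C)C)C(C)C)c(Cl)c(C)c2C(=O)OCC=C)C(O[Si](C(C)C)(C(C)C)C(C)C)=C(C)C1=O | intermediate (not isolated)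
19 | methyl 3‑(ArO)‑6‑hydroxy‑2,5‑dimethyl‑4‑(triisopropylsilyloxy)benzoate | COC(=O)c1c(C)c(Oc2cc(O[Si](C(C)C)(C(C)C)C(C)C)c(Cl)c(C)c2C(=O)OCC=C)c(O[Si](C(C)C)(C(C)C)C(C)C)c(C)c1O | intermediate
20 | methyl 3‑{2‑[(prop‑2‑enyloxy)carbonyl]‑4‑chloro‑5‑hydroxy‑3‑methylphenoxy}‑4,6‑dihydroxy‑2,5‑dimethylbenzoate | COC(=O)c1c(C)c(Oc2cc(O)c(Cl)c(C)c2C(=O)OCC=C)c(O)c(C)c1O | intermediate
21 | methyl 3‑{2‑[(prop‑2‑enyloxy)carbonyl]‑4‑chloro‑6‑[chloro(methoxy)methyl]‑5‑hydroxy‑3‑methylphenoxy}‑4,6‑dihydroxy‑2,5‑dimethylbenzoate | COC(=O)c1c(C)c(Oc2c(C(Cl)OC)c(O)c(Cl)c(C)c2C(=O)OCC=C)c(O)c(C)c1O | intermediate (not isolated)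
22 | methyl 3‑{2‑[(prop‑2‑enyloxy)carbonyl]‑4‑chloro‑6‑formyl‑5‑hydroxy‑3‑methylphenoxy}‑4,6‑dihydroxy‑2,5‑dimethylbenzoate | COC(=O)c1c(C)c(Oc2c(C=O)c(O)c(Cl)c(C)c2C(=O)OCC=C)c(O)c(C)c1O | intermediate
23 | 3‑chloro‑5‑formyl‑4‑hydroxy‑6‑[2,4‑dihydroxy‑5‑(methoxycarbonyl)‑3,6‑dimethylphenoxy]‑2‑methylbenzoic acid | COC(=O)c1c(C)c(Oc2c(C=O)c(O)c(Cl)c(C)c2C(=O)O)c(O)c(C)c1O | target

**Step count and risks**

Total steps: 13. Longest linear sequence: 11 (steps 1, 2, 3, 5, 6, 7, 8, 10, 11, 12, 13).

Step 10. What may go wrong: ketene dimerisation or amine‑induced loss of the ynol ether may outrun the cycloaddition, or the ketene may leak into the Z series and close to a pyranone. The fallback sets out from 9 and comes back at 20; it closes ring A by ionic chemistry instead of the pericyclic cascade. Acid 9 would be activated with carbonyldiimidazole to the acyl imidazole 1‑[(E)‑2‑(ArO)‑5‑methoxy‑3‑methyl‑5‑oxopent‑3‑enoyl]imidazole F1. F1 would be C‑acylated with the magnesium enolate of potassium methyl methylmalonate (MgCl2, Et3N, THF; Masamune–Brooks conditions), which after loss of CO2 gives the β‑keto ester dimethyl (E)‑4‑(ArO)‑3,6‑dimethyl‑5‑oxohept‑2‑enedioate F2. KOtBu in THF would then deprotonate C4, and the vinylogous carbanion at C2 would attack the C7 ester in a six‑membered Dieckmann‑type closure. The resulting dione should aromatise at once to the resorcinol methyl 3‑(ArO)‑4,6‑dihydroxy‑2,5‑dimethylbenzoate F3. Bu4NF/AcOH would remove the ring B silyl group to give 20; loss of that silyl group already under the basic closure would be harmless.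

Step 6. What may go wrong: the ylide may fail to add to the hindered, partly enolised ketone, or the E/Z ratio may be poor. The fallback sets out from 4 and comes back at 9; it makes the C2–C3 bond by conjugate addition instead of olefination. Di‑tert‑butyl malonate would be brominated (CBr4, DBU, THF, 0 °C) to di‑tert‑butyl 2‑bromomalonate F4, which would alkylate phenol 4 (K2CO3, acetone) to di‑tert‑butyl 2‑(ArO)malonate F5. Michael addition of F5 to methyl but‑2‑ynoate (NaH cat., THF) would give 1,1‑di‑tert‑butyl 3‑methyl (E)‑1‑(ArO)‑2‑methylprop‑2‑ene‑1,1,3‑tricarboxylate F6, with the quaternary carbon expected to settle trans to CO2Me under the equilibrating conditions. CF3CO2H would cleave both tert‑butyl esters to the malonic acid (E)‑2‑(ArO)‑2‑(4‑methoxy‑4‑oxobut‑2‑en‑2‑yl)propanedioic acid F7, which should lose CO2 on gentle warming in toluene to give 9.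

Step 5. What may go wrong: chloride 6 may be drained as its unreactive enolate while the chelated, hindered phenoxide attacks slowly, and silyl transfer between phenoxides may occur. The fallback sets out from 5 and 4 and comes back at 7; it makes the ether bond under neutral conditions by carbenoid O–H insertion. Diazo transfer to 5 (4‑acetamidobenzenesulfonyl azide, Et3N, MeCN) would give tert‑butyl 2‑diazo‑3‑oxobutanoate F8. Rh2(OAc)4 (1 mol %, CH2Cl2, rt) would turn F8 into a rhodium carbenoid, which should insert into the phenolic O–H bond of 4 faster than it cyclopropanates the isolated allyl alkene, giving 7.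

**Further compounds**

F1 | step 10 | 1‑[(E)‑2‑(ArO)‑5‑methoxy‑3‑methyl‑5‑oxopent‑3‑enoyl]imidazole | COC(=O)/C=C(\C)C(Oc1cc(O[Si](C(C)C)(C(C)C)C(C)C)c(Cl)c(C)c1C(=O)OCC=C)C(=O)n1ccnc1
F2 | step 10 | dimethyl (E)‑4‑(ArO)‑3,6‑dimethyl‑5‑oxohept‑2‑enedioate | COC(=O)/C=C(\C)C(Oc1cc(O[Si](C(C)C)(C(C)C)C(C)C)c(Cl)c(C)c1C(=O)OCC=C)C(=O)C(C)C(=O)OC
F3 | step 10 | methyl 3‑(ArO)‑4,6‑dihydroxy‑2,5‑dimethylbenzoate | COC(=O)c1c(C)c(Oc2cc(O[Si](C(C)C)(C(C)C)C(C)C)c(Cl)c(C)c2C(=O)OCC=C)c(O)c(C)c1O
F4 | step 6 | di‑tert‑butyl 2‑bromomalonate | CC(C)(C)OC(=O)C(Br)C(=O)OC(C)(C)C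
F5 | step 6 | di‑tert‑butyl 2‑(ArO)malonate | CC(C)(C)OC(=O)C(Oc1cc(O[Si](C(C)C)(C(C)C)C(C)C)c(Cl)c(C)c1C(=O)OCC=C)C(=O)OC(C)(C)C
F6 | step 6 | 1,1‑di‑tert‑butyl 3‑methyl (E)‑1‑(ArO)‑2‑methylprop‑2‑ene‑1,1,3‑tricarboxylate | COC(=O)/C=C(\C)C(Oc1cc(O[Si](C(C)C)(C(C)C)C(C)C)c(Cl)c(C)c1C(=O)OCC=C)(C(=O)OC(C)(C)C)C(=O)OC(C)(C)C
F7 | step 6 | (E)‑2‑(ArO)‑2‑(4‑methoxy‑4‑oxobut‑2‑en‑2‑yl)propanedioic acid | COC(=O)/C=C(\C)C(Oc1cc(O[Si](C(C)C)(C(C)C)C(C)C)c(Cl)c(C)c1C(=O)OCC=C)(C(=O)O)C(=O)O
F8 | step 5 | tert‑butyl 2‑diazo‑3‑oxobutanoate | CC(=O)C(=[N+]=[N-])C(=O)OC(C)(C)C
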